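**Plan**

1. Ring A is named by the chromene numbering of the target (O1, C2, C3, C4, C4a, C5 to C8, C8a); ring B is the 4-hydroxyphenyl ring. The retrosynthesis cuts, in order: the ring B silyl ether; C4–C4a of the pyran (back to an aryl 2-methylbut-3-yn-2-yl ether on O1); C8–prenyl (back to a prenyl ether on the C5 oxygen, para across ring A); the O–C and O–Si bonds; and C6–C(=O) (Hoesch) to phloroglucinol and (4-hydroxyphenyl)acetonitrile.
2. Forward: both benzene rings are bought and joined by acylation. The four hydroxyls are then etherified one at a time in the order of their acidity and accessibility (O1 propargylic, ring B silyl, C7 methyl, C5 prenyl).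
3. A europium-catalysed para-Claisen–Cope shift moves the prenyl group from the C5 oxygen to C8 and frees the chelated C5 hydroxyl. The pyran ring, the only ring made, is then closed by gold-catalysed 6-endo-dig hydroarylation, and desilylation ends the route.
4. Enabling feature: O1 sits on C8a between C8 and C4a. Once C8 carries the prenyl group, C4a is the only CH left on ring A; it is ortho to O1 and to the C5 hydroxyl and para to the C7 methoxy group, so the gold-activated alkyne held by O1–C2(CH3)2 can only attack there.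
5. Stereochemistry: the target has no stereocentre; the C3=C4 bond is cis because it lies in the six-membered ring, and the prenyl alkene carries two identical methyl groups.

Key step: step 7

Remark: the SMILES carry no stereodescriptors because no stereocentre is kept; the transient dienones 9 and 10 are racemic at their one sp3 ring carbon.

**Route**

Step 1
Reactants: 1 phloroglucinol; 2 (4-hydroxyphenyl)acetonitrile
Product: 4 2-(4-hydroxyphenyl)-1-(2,4,6-trihydroxyphenyl)ethan-1-one, via ketiminium chloride 3 (not isolated)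
Conditions: HCl (g), ZnCl2, Et2O, 0 °C; then H2O, 100 °C
Reagents that add atoms: water, O
Why: Hoesch reaction, in which the nitrile activated by HCl and ZnCl2 acylates the threefold-activated, symmetric phloroglucinol once (the iminium salt 3 deactivates the ring and separates) and hydrolysis of 3 should give the ketone, with no regiochemical question because the three ring CH are equivalent.

Step 2
Reactants: 4 2-(4-hydroxyphenyl)-1-(2,4,6-trihydroxyphenyl)ethan-1-one
Product: 5 1-{2,6-dihydroxy-4-[(2-methylbut-3-yn-2-yl)oxy]phenyl}-2-(4-hydroxyphenyl)ethan-1-one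
Conditions: 3-chloro-3-methylbut-1-yne (1.05 equiv), DBU (1.0 equiv), CuCl2·2H2O (1 mol %), MeCN, −5 to 0 °C
Reagents that add atoms: 3-chloro-3-methylbut-1-yne, CC(C)(Cl)C#C
Why: Copper-catalysed propargylic etherification of a phenol, in which one equivalent of base should ionise only the hydroxyl para to the ketone (the future O1, the most acidic of the four), so that the tertiary ether forms there and not at ring B or at the two hydrogen-bonded ortho hydroxyls.

Step 3
Reactants: 5 the O1 propargylic ether
Product: 6 1-{2,6-dihydroxy-4-[(2-methylbut-3-yn-2-yl)oxy]phenyl}-2-{4-[(triisopropylsilyl)oxy]phenyl}ethan-1-one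
Conditions: TIPSCl (1.1 equiv), imidazole, DMF, 0 °C to rt
Reagents that add atoms: chlorotriisopropylsilane (TIPSCl), CC(C)[Si](Cl)(C(C)C)C(C)C
Why: Silylation of a phenol, in which the bulky silyl chloride should react at the ring B hydroxyl, the only one that is neither hydrogen-bonded to the ketone nor flanked by the acyl group.

Step 4
Reactants: 6 the ring B silyl ether
Product: 7 1-{2-hydroxy-6-methoxy-4-[(2-methylbut-3-yn-2-yl)oxy]phenyl}-2-{4-[(triisopropylsilyl)oxy]phenyl}ethan-1-one
Conditions: Me2SO4 (1.05 equiv), K2CO3, acetone, 45 °C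
Reagents that add atoms: dimethyl sulfate, COS(=O)(=O)OC
Why: Williamson methylation of a symmetric 2,6-dihydroxyaryl ketone, in which either ortho hydroxyl gives the same product and the hydroxyl that remains is locked in a strong hydrogen bond to the ketone, so that one equivalent should stop at the monomethyl ether while K2CO3 in acetone leaves the benzylic methylene, the alkyne and the silyl ether alone.

Step 5
Reactants: 7 the C7 methyl ether
Product: 8 1-{2-methoxy-6-[(3-methylbut-2-en-1-yl)oxy]-4-[(2-methylbut-3-yn-2-yl)oxy]phenyl}-2-{4-[(triisopropylsilyl)oxy]phenyl}ethan-1-one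
Conditions: 3-methylbut-2-en-1-ol, PPh3, DIAD, THF, 0 °C to rt
Reagents that add atoms: 3-methylbut-2-en-1-ol, CC(C)=CCO
Why: Mitsunobu etherification, in which the chelated phenol is acidic enough to act as the pronucleophile and the ketone methylene is not, so that the primary allylic alcohol should be joined at oxygen by SN2 displacement without the strong base that C-alkylation would need.

Step 6
Reactants: 8 the C5 prenyl ether
Product: 11 1-{6-hydroxy-2-methoxy-3-(3-methylbut-2-en-1-yl)-4-[(2-methylbut-3-yn-2-yl)oxy]phenyl}-2-{4-[(triisopropylsilyl)oxy]phenyl}ethan-1-one, via ortho-dienone 9 (not isolated), via para-dienone 10 (not isolated)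
Conditions: Eu(fod)3 (10 mol %; fod = 6,6,7,7,8,8,8-heptafluoro-2,2-dimethyloctane-3,5-dionate), CHCl3, 60 °C, sealed tube
Reagents that add atoms: none
Why: Tandem para-Claisen–Cope rearrangement, in which chelation of europium between the ketone and the C5 ether oxygen should speed the first [3,3] shift to C4a (9, reverse prenyl), the second [3,3] shift carries the group on to C8 with normal prenyl connectivity (10) and enolisation gives the hydrogen-bonded phenol, while the unchelated tertiary propargylic ether, which rearranges only well above 120 °C, should stay intact.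

Step 7
Reactants: 11 the C8-prenyl phenol with the O1 propargylic ether
Product: 12 1-[5-hydroxy-7-methoxy-2,2-dimethyl-8-(3-methylbut-2-en-1-yl)-2H-chromen-6-yl]-2-{4-[(triisopropylsilyl)oxy]phenyl}ethan-1-one
Conditions: Ph3PAuNTf2 (3 mol %), CH2Cl2, rt
Reagents that add atoms: none
Why: The cationic gold complex coordinates to the terminal alkyne of 11, ring carbon C4a attacks the terminal alkyne carbon anti to gold in an electrophilic aromatic substitution, and rearomatisation followed by protodeauration gives the 2H-chromene and returns the catalyst. The closest known reaction type is the gold-catalysed intramolecular hydroarylation (cycloisomerisation) of aryl propargyl ethers to 2H-chromenes, which is established for aryl 2-methylbut-3-yn-2-yl ethers. The pyran ring closes in the 6-endo-dig mode by forming the C4–C4a bond, with the O1–C2 bond already in place and the gem-dimethyl group favouring the folded conformer. No stereocentre is formed, and the C3=C4 double bond is cis by virtue of the ring. Site selectivity is secured by the substrate: of the two carbons ortho to O1, C8 carries the prenyl group, so only C4a is open, and C4a is the most nucleophilic position of ring A (ortho to O1 and to the C5 hydroxyl, para to the C7 methoxy group, only meta to the ketone). The step also needs the alkyne to react in preference to the prenyl alkene (whose attack would require an eight-membered ring) and 6-endo closure in preference to 5-exo, which terminal aryl propargyl ethers show under gold catalysis.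

Step 8
Reactants: 12 the silyl-protected chromene
Product: 13 1-[5-hydroxy-7-methoxy-2,2-dimethyl-8-(3-methylbut-2-en-1-yl)-2H-chromen-6-yl]-2-(4-hydroxyphenyl)ethan-1-one
Conditions: Bu4NF, AcOH, THF, 0 °C
Reagents that add atoms: none
Why: Fluoride cleavage of an aryl silyl ether, buffered with acetic acid so that the phenoxide is protonated at once, under which the chromene, the prenyl group, the methyl ether and the ketone should be inert.

**Compound list**

1 | phloroglucinol (benzene-1,3,5-triol) | Oc1cc(O)cc(O)c1 | starting material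
2 | (4-hydroxyphenyl)acetonitrile | N#CCc1ccc(O)cc1 | starting material
3 | 2-(4-hydroxyphenyl)-1-(2,4,6-trihydroxyphenyl)ethan-1-iminium chloride | [NH2+]=C(Cc1ccc(O)cc1)c1c(O)cc(O)cc1O.[Cl-] | intermediate (not isolated)
4 | 2-(4-hydroxyphenyl)-1-(2,4,6-trihydroxyphenyl)ethan-1-one | O=C(Cc1ccc(O)cc1)c1c(O)cc(O)cc1O | intermediate
5 | 1-{2,6-dihydroxy-4-[(2-methylbut-3-yn-2-yl)oxy]phenyl}-2-(4-hydroxyphenyl)ethan-1-one | C#CC(C)(C)Oc1cc(O)c(C(=O)Cc2ccc(O)cc2)c(O)c1 | intermediate
6 | 1-{2,6-dihydroxy-4-[(2-methylbut-3-yn-2-yl)oxy]phenyl}-2-{4-[(triisopropylsilyl)oxy]phenyl}ethan-1-one | C#CC(C)(C)Oc1cc(O)c(C(=O)Cc2ccc(O[Si](C(C)C)(C(C)C)C(C)C)cc2)c(O)c1 | intermediate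
7 | 1-{2-hydroxy-6-methoxy-4-[(2-methylbut-3-yn-2-yl)oxy]phenyl}-2-{4-[(triisopropylsilyl)oxy]phenyl}ethan-1-one | COc1cc(OC(C)(C)C#C)cc(O)c1C(=O)Cc1ccc(O[Si](C(C)C)(C(C)C)C(C)C)cc1 | intermediate
8 | 1-{2-methoxy-6-[(3-methylbut-2-en-1-yl)oxy]-4-[(2-methylbut-3-yn-2-yl)oxy]phenyl}-2-{4-[(triisopropylsilyl)oxy]phenyl}ethan-1-one | COc1cc(OC(C)(C)C#C)cc(OCC=C(C)C)c1C(=O)Cc1ccc(O[Si](C(C)C)(C(C)C)C(C)C)cc1 | intermediate
9 | ortho-dienone: 3-methoxy-6-(2-methylbut-3-en-2-yl)-5-[(2-methylbut-3-yn-2-yl)oxy]-2-({4-[(triisopropylsilyl)oxy]phenyl}acetyl)cyclohexa-2,4-dien-1-one | COC1=C(C(=O)Cc2ccc(O[Si](C(C)C)(C(C)C)C(C)C)cc2)C(=O)C(C(C)(C)C=C)C(OC(C)(C)C#C)=C1 | intermediate (not isolated)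
10 | para-dienone: 3-methoxy-4-(3-methylbut-2-en-1-yl)-5-[(2-methylbut-3-yn-2-yl)oxy]-2-({4-[(triisopropylsilyl)oxy]phenyl}acetyl)cyclohexa-2,5-dien-1-one | COC1=C(C(=O)Cc2ccc(O[Si](C(C)C)(C(C)C)C(C)C)cc2)C(=O)C=C(OC(C)(C)C#C)C1CC=C(C)C | intermediate (not isolated)
11 | 1-{6-hydroxy-2-methoxy-3-(3-methylbut-2-en-1-yl)-4-[(2-methylbut-3-yn-2-yl)oxy]phenyl}-2-{4-[(triisopropylsilyl)oxy]phenyl}ethan-1-one | COc1c(CC=C(C)C)c(OC(C)(C)C#C)cc(O)c1C(=O)Cc1ccc(O[Si](C(C)C)(C(C)C)C(C)C)cc1 | intermediate
12 | 1-[5-hydroxy-7-methoxy-2,2-dimethyl-8-(3-methylbut-2-en-1-yl)-2H-chromen-6-yl]-2-{4-[(triisopropylsilyl)oxy]phenyl}ethan-1-one | COc1c(CC=C(C)C)c2c(c(O)c1C(=O)Cc1ccc(O[Si](C(C)C)(C(C)C)C(C)C)cc1)C=CC(C)(C)O2 | intermediate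
13 | 1-[5-hydroxy-7-methoxy-2,2-dimethyl-8-(3-methylbut-2-en-1-yl)-2H-chromen-6-yl]-2-(4-hydroxyphenyl)ethan-1-one | COc1c(CC=C(C)C)c2c(c(O)c1C(=O)Cc1ccc(O)cc1)C=CC(C)(C)O2 | target

**Totals and risks**

Total step count: 8. Longest linear sequence: 8 steps (fully linear; both starting materials enter in step 1).

Steps most likely to fail:

Step 6. The first [3,3] shift may stop at C4a by enolisation of the ortho-dienone (giving the reverse-prenyl phenol). The Lewis acid may ionise the allylic or the tertiary propargylic ether. The europium chelate may also be too weak on the twisted, doubly ortho-substituted ketone, so that the temperature then needed would start the propargylic ether rearranging without regiocontrol. The fallback changes the order of events and sets out from 7. Heating 7 in N,N-diethylaniline at 190 °C should start a propargyl Claisen shift, hydrogen shift and oxa-6π closure, directed to C4a by the bond fixation that the hydrogen-bonded C5 hydroxyl imposes, to give 1-(5-hydroxy-7-methoxy-2,2-dimethyl-2H-chromen-6-yl)-2-{4-[(triisopropylsilyl)oxy]phenyl}ethan-1-one F1. Mitsunobu reaction of this with 3-methylbut-2-en-1-ol (PPh3, DIAD, THF) should give 1-{7-methoxy-2,2-dimethyl-5-[(3-methylbut-2-en-1-yl)oxy]-2H-chromen-6-yl}-2-{4-[(triisopropylsilyl)oxy]phenyl}ethan-1-one F2. With both ortho positions of that ether substituted, an uncatalysed para-Claisen–Cope shift in N,N-diethylaniline at 200 °C can only end at C8, and the fallback comes back to the route at 12.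

Step 7. The cationic gold catalyst may ionise the tertiary propargylic ether with loss of the side chain, adventitious water may hydrate the alkyne, or 5-exo closure or the prenyl alkene may compete. The fallback sets out from 11 and replaces π-acid catalysis by a metal-free pericyclic cascade, in which the carbon–carbon bond is made by a sigmatropic shift and the ring is closed at oxygen. Heating 11 in o-xylene at 140 °C should cause an aromatic propargyl Claisen shift to C4a, the only free ortho position, and enolisation to 1-{2,4-dihydroxy-6-methoxy-3-(3-methylbuta-1,2-dien-1-yl)-5-(3-methylbut-2-en-1-yl)phenyl}-2-{4-[(triisopropylsilyl)oxy]phenyl}ethan-1-one F3. A [1,5] hydrogen shift should then give the ortho-quinone methide (6Z)-5-hydroxy-3-methoxy-2-(3-methylbut-2-en-1-yl)-6-(3-methylbut-2-en-1-ylidene)-4-({4-[(triisopropylsilyl)oxy]phenyl}acetyl)cyclohexa-2,4-dien-1-one F4, and oxa-6π electrocyclisation closes the pyran. The fallback comes back to the route at 12.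

Step 2. Differentiation of the O1 hydroxyl from the ring B phenol rests on acidity alone, so alkylation at ring B or double alkylation may erode the step. The fallback protects ring B before the acylation and sets out from 2. Pivaloyl chloride and Et3N in CH2Cl2 should give 4-(cyanomethyl)phenyl 2,2-dimethylpropanoate F5. Hoesch reaction of this with 1 (HCl, ZnCl2, Et2O, 0 °C) should give 1-(2,4,6-trihydroxyphenyl)-2-{4-[(2,2-dimethylpropanoyl)oxy]phenyl}ethan-1-iminium chloride F6, and hydrolysis in hot water should give 4-[2-oxo-2-(2,4,6-trihydroxyphenyl)ethyl]phenyl 2,2-dimethylpropanoate F7. In F7 the hydroxyl para to the ketone is the only one that is both free of hydrogen bonding and unprotected, so the etherification conditions of step 2 should give 4-(2-{2,6-dihydroxy-4-[(2-methylbut-3-yn-2-yl)oxy]phenyl}-2-oxoethyl)phenyl 2,2-dimethylpropanoate F8. Methanolysis of the pivalate (K2CO3, MeOH, rt) brings the fallback back to the route at 5.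

**Further compounds**

F1 | step 6 | 1-(5-hydroxy-7-methoxy-2,2-dimethyl-2H-chromen-6-yl)-2-{4-[(triisopropylsilyl)oxy]phenyl}ethan-1-one | COc1cc2c(c(O)c1C(=O)Cc1ccc(O[Si](C(C)C)(C(C)C)C(C)C)cc1)C=CC(C)(C)O2
F2 | step 6 | 1-{7-methoxy-2,2-dimethyl-5-[(3-methylbut-2-en-1-yl)oxy]-2H-chromen-6-yl}-2-{4-[(triisopropylsilyl)oxy]phenyl}ethan-1-one | COc1cc2c(c(OCC=C(C)C)c1C(=O)Cc1ccc(O[Si](C(C)C)(C(C)C)C(C)C)cc1)C=CC(C)(C)O2
F3 | step 7 | 1-{2,4-dihydroxy-6-methoxy-3-(3-methylbuta-1,2-dien-1-yl)-5-(3-methylbut-2-en-1-yl)phenyl}-2-{4-[(triisopropylsilyl)oxy]phenyl}ethan-1-one | COc1c(CC=C(C)C)c(O)c(C=C=C(C)C)c(O)c1C(=O)Cc1ccc(O[Si](C(C)C)(C(C)C)C(C)C)cc1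
F4 | step 7 | (6Z)-5-hydroxy-3-methoxy-2-(3-methylbut-2-en-1-yl)-6-(3-methylbut-2-en-1-ylidene)-4-({4-[(triisopropylsilyl)oxy]phenyl}acetyl)cyclohexa-2,4-dien-1-one | COC1=C(CC=C(C)C)C(=O)/C(=C\C=C(C)C)C(O)=C1C(=O)Cc1ccc(O[Si](C(C)C)(C(C)C)C(C)C)cc1
F5 | step 2 | 4-(cyanomethyl)phenyl 2,2-dimethylpropanoate | CC(C)(C)C(=O)Oc1ccc(CC#N)cc1
F6 | step 2 | 1-(2,4,6-trihydroxyphenyl)-2-{4-[(2,2-dimethylpropanoyl)oxy]phenyl}ethan-1-iminium chloride | CC(C)(C)C(=O)Oc1ccc(CC(=[NH2+])c2c(O)cc(O)cc2O)cc1.[Cl-]
F7 | step 2 | 4-[2-oxo-2-(2,4,6-trihydroxyphenyl)ethyl]phenyl 2,2-dimethylpropanoate | CC(C)(C)C(=O)Oc1ccc(CC(=O)c2c(O)cc(O)cc2O)cc1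
F8 | step 2 | 4-(2-{2,6-dihydroxy-4-[(2-methylbut-3-yn-2-yl)oxy]phenyl}-2-oxoethyl)phenyl 2,2-dimethylpropanoate | CC(C)(C)C(=O)Oc1ccc(CC(=O)c2c(O)cc(OC(C)(C)C#C)cc2O)cc1
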